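Colleague, here is the flask you asked about, with your hunch that raising first nucleophile from 0.300 M to 0.450 M puts target ahead.

- south-west: starting material 0.10 M; first nucleophile 0.300 M; second nucleophile 0.0900 M; protic impurity 2.00 mM; time 40 h
- north-west: starting material 0.10 M; first nucleophile 0.450 M; second nucleophile 0.0900 M; protic impurity 2.00 mM; time 40 h

    intermediate → solvolysis product (k1 = 0.146 min⁻¹)
    target ⇌ isomer of the product (K2 = 0.44, k2 = 0.00216 min⁻¹)
    starting material + protic impurity → quenched substrate (k3 = 0.317 M⁻¹ min⁻¹)
    starting material → intermediate (k4 = 0.00184 min⁻¹)
    first nucleophile + intermediate → target (k5 = 0.841 M⁻¹ min⁻¹)
    starting material + intermediate → side product (k6 = 0.0880 M⁻¹ min⁻¹)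
    second nucleophile + intermediate → other capture product (k7 = 22.8 M⁻¹ min⁻¹)

- which of the two there is more of at the end, south-west (other capture product / target)
- which of the two there is more of at the end, north-west (other capture product / target)
- how much target is there at the end, in percent of the starting material charged: south-west
- how much target is there at the end, in percent of the starting material charged: north-west

- percent here means starting material units held: one side product counts as two
- run time (south-west): 40 h

You need one concentration for this. Ionisation of starting material is the rate-limiting step: intermediate is consumed at 0.398 min⁻¹ or more, faster than the 0.00184 min⁻¹ of its making, so it holds a steady state and each ionisation merely chooses a path. Write [D] for second nucleophile. Take the solvolysis constant plus the capture rate by first nucleophile, and divide by the capture constant of second nucleophile: that gives 17.5 mM south-west, 23.0 mM north-west. Call this the crossover concentration: with [D] equal to it, second nucleophile takes half of the intermediate. Well above it [D] falls nearly zero-order, at the pace of ionisation; well below it, first-order.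

Integrating, with L = ln(charged [D]/[D]) and first nucleophile held at its charge, units captured equal the [D] lost plus crossover times L. Protic impurity meets starting material at 0.0317 min⁻¹, faster than ionisation, so I take it off first and have 96.8 mM to place. South-west, trying [D] at the crossover places 101 mM, slightly over. Each unit of L costs twice the crossover there, which corrects L to 1.51; north-west the same gives 1.33. Target plus isomer is L times the first-nucleophile capture rate over the second's capture constant. Target's forward half-life of 5.3 h is short against 40 h, so I split the pair by 0.44. My reckoning: target 11.6% south-west, 15.3% north-west, and other capture product ahead in both.

The forecast, reasoning that “The intermediate stays at steady state”, says 11.5% and 15%, just under mine, with other capture product ahead south-west and other capture product north-west.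

The simulation gives target 11.4% south-west and 15.0% north-west, against other capture product at 70.3% and 66.3%.

In the north-west flask at 6.15 h, second nucleophile was taking intermediate 3.3 times as fast as first nucleophile was. At the end of that flask [D] reads 23.7 mM, close to the crossover of 23.0 mM.

Now take the neighbour of north-west charged with 0.022 M of second nucleophile, close to that same crossover, so at the start second nucleophile takes about half of the intermediate. Counting its whole charge as captured, L is 3.25, which gives target 37.5%. That flask ends with 36.7% target, ahead of other capture product at 21.3% and solvolysis product at 21.7%.

All constants come from no measurement; what happens was integrated by code.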